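**Plan** (labdane numbering, C-1 to C-20; C-19 is the C-4 carbon cis to CH3-20)

- Retrosynthesis: remove the two acetates and unmask the C-15 acid and C-19 aldehyde; cut C12–C13 (B-alkyl Suzuki–Miyaura) and C11=C12 (Wittig); cut C5–C10 and C8–C9 together (intramolecular Diels–Alder, with the Δ7 alkene written as a Δ6 allylsilane); cut C5=C6 (Horner–Wadsworth–Emmons) and C1–C2 (vinylogous Mukaiyama aldol); cut C4–C5 and C4–CH3 (Fráter–Seebach alkylations of diethyl (R)-malate).
- Enabling feature: ring B is a cyclohexene in which the C5–C10 and C8–C9 bonds flank C9–C10. With C-11 as a formyl group, C9=C10 is an activated dienophile and C5=C6–C7=C8 a diene, joined through ring A atoms C-1 to C-4 (a 1,3,9-decatriene). A silyl group on C-8 makes the adduct an allylsilane whose protodesilylation places the alkene at C7=C8.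
- Forward order: the chain is built first (C-2 to C-4 core from malate, then the C-5 to C-8 silyl diene, then the C-1/C-9 to C-11 enoate); rings A and B arise in one step; the C-12 to C-16 side chain follows; the helpers (C-8 silyl group, C-2/C-3 dioxolane ring, tert-butyl ester) leave in one acid step before acetylation.
- Stereochemistry: C-3 from (R)-malate; C-4 from two anti-selective enolate alkylations; C-2 from a 1,2-anti (non-chelation) aldol addition; C-5, C-9 and C-10 from the cycloaddition (E-dienophile, formyl-endo transition state, chair tether with the C-2 oxygen equatorial); 13E from an E-enol triflate.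

Key step: step 16

Assumption: silyl ketene acetal 21 is used as the isomer mixture formed in step 11; its C=C geometry (left undefined in the SMILES) is lost in step 12.

**Step 1**
Reactants: 1 diethyl (R)-malate; 2 iodomethane
Product: 3 diethyl (2R,3S)-2-hydroxy-3-methylbutanedioate
Conditions: LiN(i-Pr)2 (2.2 equiv), THF, −78 to −20 °C; then 2, −78 °C to rt
Reagents that add atoms: iodomethane, CI
Why: Fráter–Seebach alkylation: the chelated alkoxide–enolate dianion should be methylated on the face anti to the C–O bond, under control of the malate stereocenter (future C-3).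

**Step 2**
Reactants: 3 diethyl (2R,3S)-2-hydroxy-3-methylbutanedioate; 4 3-bromoprop-1-ene
Product: 5 diethyl (2S,3R)-3-hydroxy-2-methyl-2-(prop-2-en-1-yl)butanedioate
Conditions: LiN(i-Pr)2 (2.2 equiv), THF/DMPU, −78 to −10 °C; then 4, −78 °C to rt
Reagents that add atoms: 3-bromoprop-1-ene, C=CCBr
Why: second Fráter–Seebach alkylation: the tetrasubstituted alkoxide–enolate should again be attacked anti to the C–O bond, so the allyl group (future C-5) ends anti and the methyl group syn to the C-3 oxygen, which is the C-4 configuration of the target.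

**Step 3**
Reactants: 5 diethyl (2S,3R)-3-hydroxy-2-methyl-2-(prop-2-en-1-yl)butanedioate; 6 triethylsilyl trifluoromethanesulfonate
Product: 7 diethyl (2S,3R)-2-methyl-2-(prop-2-en-1-yl)-3-[(triethylsilyl)oxy]butanedioate
Conditions: 6, 2,6-lutidine, CH2Cl2, 0 °C
Reagents that add atoms: triethylsilyl trifluoromethanesulfonate, CC[Si](CC)(CC)OS(=O)(=O)C(F)(F)F
Why: silyl triflate silylation of the hindered secondary alcohol; the TES ether prevents retro-aldol cleavage after step 5 and removes the chelating hydroxyl before step 12.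

**Step 4**
Reactants: 7 diethyl (2S,3R)-2-methyl-2-(prop-2-en-1-yl)-3-[(triethylsilyl)oxy]butanedioate
Product: 8 diethyl (2S,3R)-2-methyl-2-[(1E)-prop-1-en-1-yl]-3-[(triethylsilyl)oxy]butanedioate
Conditions: RuHCl(CO)(PPh3)3 (5 mol %), toluene, 90 °C
Reagents that add atoms: none
Why: ruthenium hydride alkene isomerisation (hydrometalation then β-hydride elimination) moves the double bond one position inward and the quaternary C-4 blocks further migration; the alkene geometry is irrelevant because step 5 cleaves it.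

**Step 5**
Reactants: 8 diethyl (2S,3R)-2-methyl-2-[(1E)-prop-1-en-1-yl]-3-[(triethylsilyl)oxy]butanedioate; 9 ozone
Product: 10 diethyl (2R,3R)-2-formyl-2-methyl-3-[(triethylsilyl)oxy]butanedioate
Conditions: O3, CH2Cl2, −78 °C; then PPh3, −78 °C to rt
Reagents that add atoms: ozone, [O-][O+]=O
Why: ozonolysis with reductive work-up cleaves the propenyl group to the non-enolisable α-quaternary aldehyde (C-5) and leaves both esters and the silyl ether untouched.

**Step 6**
Reactants: 11 ethyl but-2-ynoate; 12 2-[dimethyl(phenyl)silyl]-4,4,5,5-tetramethyl-1,3,2-dioxaborolane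
Product: 13 ethyl (2E)-3-[dimethyl(phenyl)silyl]but-2-enoate
Conditions: CuSO4 (1 mol %), 4-methylpyridine (5 mol %), H2O, rt
Reagents that add atoms: 2-[dimethyl(phenyl)silyl]-4,4,5,5-tetramethyl-1,3,2-dioxaborolane, CC1(C)OB(OC1(C)C)[Si](C)(C)c1ccccc1
Why: copper-catalysed conjugate silyl transfer (syn silylcupration of the ynoate, then protonation with retention) should place silicon trans to the ester, i.e. the E-β-silyl enoate.

**Step 7**
Reactants: 13 ethyl (2E)-3-[dimethyl(phenyl)silyl]but-2-enoate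
Product: 14 (2E)-3-[dimethyl(phenyl)silyl]but-2-en-1-ol
Conditions: i-Bu2AlH (2.5 equiv), CH2Cl2, −78 to 0 °C
Reagents that add atoms: none
Why: aluminium hydride 1,2-reduction of the enoate to the allylic alcohol; the vinylsilane geometry is not touched.

**Step 8**
Reactants: 14 (2E)-3-[dimethyl(phenyl)silyl]but-2-en-1-ol; 15 triethyl phosphite
Product: 16 diethyl {(2E)-3-[dimethyl(phenyl)silyl]but-2-en-1-yl}phosphonate
Conditions: 15 (3 equiv), ZnI2 (1.5 equiv), toluene, 110 °C
Reagents that add atoms: triethyl phosphite, CCOP(OCC)OCC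
Why: Michaelis–Arbuzov-type phosphonylation of the allylic alcohol through its phosphite, promoted by ZnI2; reaction at the primary terminus keeps the E-vinylsilane.

**Step 9**
Reactants: 10 diethyl (2R,3R)-2-formyl-2-methyl-3-[(triethylsilyl)oxy]butanedioate; 16 diethyl {(2E)-3-[dimethyl(phenyl)silyl]but-2-en-1-yl}phosphonate
Product: 17 diethyl (2S,3R)-2-{(1E,3E)-4-[dimethyl(phenyl)silyl]penta-1,3-dien-1-yl}-2-methyl-3-[(triethylsilyl)oxy]butanedioate
Conditions: 16, n-BuLi, THF, −78 °C; then 10, −78 to 0 °C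
Reagents that add atoms: diethyl {(2E)-3-[dimethyl(phenyl)silyl]but-2-en-1-yl}phosphonate, CCOP(=O)(OCC)C/C=C(\C)[Si](C)(C)c1ccccc1
Why: Horner–Wadsworth–Emmons olefination: the lithiated allylic phosphonate adds through its α-carbon to the non-enolisable aldehyde and syn-elimination should give the E-C5=C6 alkene, the C7=C8 geometry being carried over from 16.

**Step 10**
Reactants: 17 diethyl (2S,3R)-2-{(1E,3E)-4-[dimethyl(phenyl)silyl]penta-1,3-dien-1-yl}-2-methyl-3-[(triethylsilyl)oxy]butanedioate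
Product: 18 ethyl (2S,3R)-2-{(1E,3E)-4-[dimethyl(phenyl)silyl]penta-1,3-dien-1-yl}-2-methyl-4-oxo-3-[(triethylsilyl)oxy]butanoate
Conditions: i-Bu2AlH (1.1 equiv), CH2Cl2, −78 °C
Reagents that add atoms: none
Why: partial ester reduction: at −78 °C the hydride attacks the less hindered α-silyloxy ester and the aluminium hemiacetal survives until work-up, while the ester on the quaternary carbon is shielded.

**Step 11**
Reactants: 19 methyl 3-methylbut-2-enoate; 20 chlorotrimethylsilane
Product: 21 [(1-methoxy-3-methylbuta-1,3-dien-1-yl)oxy]trimethylsilane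
Conditions: LiN(i-Pr)2, THF, −78 °C; then 20
Reagents that add atoms: chlorotrimethylsilane, C[Si](C)(C)Cl
Why: kinetic γ-deprotonation of the senecioate and O-silylation give the vinylogous silyl ketene acetal.

**Step 12**
Reactants: 18 ethyl (2S,3R)-2-{(1E,3E)-4-[dimethyl(phenyl)silyl]penta-1,3-dien-1-yl}-2-methyl-4-oxo-3-[(triethylsilyl)oxy]butanoate; 21 [(1-methoxy-3-methylbuta-1,3-dien-1-yl)oxy]trimethylsilane
Product: 22 8-ethyl 1-methyl (2E,5S,6R,7S)-7-{(1E,3E)-4-[dimethyl(phenyl)silyl]penta-1,3-dien-1-yl}-5-hydroxy-3,7-dimethyl-6-[(triethylsilyl)oxy]oct-2-enedioate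
Conditions: 21 (1.5 equiv), BF3·OEt2 (1.2 equiv), CH2Cl2, −78 °C
Reagents that add atoms: [(1-methoxy-3-methylbuta-1,3-dien-1-yl)oxy]trimethylsilane, COC(O[Si](C)(C)C)=CC(C)=C
Why: vinylogous Mukaiyama aldol reaction at the γ-carbon of 21; BF3 cannot chelate, so the polar Felkin–Anh transition state should place the new C-2 hydroxyl anti to the C-3 silyloxy group, and the s-trans dienolate gives the E-enoate.

**Step 13**
Reactants: 22 8-ethyl 1-methyl (2E,5S,6R,7S)-7-{(1E,3E)-4-[dimethyl(phenyl)silyl]penta-1,3-dien-1-yl}-5-hydroxy-3,7-dimethyl-6-[(triethylsilyl)oxy]oct-2-enedioate; 23 2,2-dimethoxypropane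
Product: 25 ethyl (2S,3E,5E)-6-[dimethyl(phenyl)silyl]-2-{(4R,5S)-5-[(2E)-4-methoxy-2-methyl-4-oxobut-2-en-1-yl]-2,2-dimethyl-1,3-dioxolan-4-yl}-2-methylhepta-3,5-dienoate, via diol 24 (not isolated)
Conditions: PPTS (20 mol %), MeOH, 40 °C; concentrate; then 23, acetone, PPTS, rt
Reagents that add atoms: 2,2-dimethoxypropane, COC(C)(C)OC
Why: acid-catalysed methanolysis of the TES ether and transketalisation of the resulting anti-diol give the cis-dioxolane, a temporary ring that protects C-2/C-3 and holds C-1 and C-4 gauche for the ring closure.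

**Step 14**
Reactants: 25 ethyl (2S,3E,5E)-6-[dimethyl(phenyl)silyl]-2-{(4R,5S)-5-[(2E)-4-methoxy-2-methyl-4-oxobut-2-en-1-yl]-2,2-dimethyl-1,3-dioxolan-4-yl}-2-methylhepta-3,5-dienoate
Product: 26 (2R,3E,5E)-6-[dimethyl(phenyl)silyl]-2-{(4R,5S)-5-[(2E)-4-hydroxy-2-methylbut-2-en-1-yl]-2,2-dimethyl-1,3-dioxolan-4-yl}-2-methylhepta-3,5-dien-1-ol
Conditions: i-Bu2AlH (6 equiv), CH2Cl2, −78 to 0 °C
Reagents that add atoms: none
Why: exhaustive aluminium hydride reduction converts the enoate into the allylic alcohol and the hindered C-19 ester into the primary alcohol in one operation.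

**Step 15**
Reactants: 26 (2R,3E,5E)-6-[dimethyl(phenyl)silyl]-2-{(4R,5S)-5-[(2E)-4-hydroxy-2-methylbut-2-en-1-yl]-2,2-dimethyl-1,3-dioxolan-4-yl}-2-methylhepta-3,5-dien-1-ol
Product: 27 (2E)-4-{(4S,5R)-5-[(2R,3E,5E)-6-[dimethyl(phenyl)silyl]-1-hydroxy-2-methylhepta-3,5-dien-2-yl]-2,2-dimethyl-1,3-dioxolan-4-yl}-3-methylbut-2-enal
Conditions: MnO2 (20 equiv), CH2Cl2, rt
Reagents that add atoms: none
Why: allylic oxidation: MnO2 should oxidise only the allylic alcohol to the E-enal and leave the neopentyl C-19 alcohol and the alkene geometry untouched.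

**Step 16**
Reactants: 27 (2E)-4-{(4S,5R)-5-[(2R,3E,5E)-6-[dimethyl(phenyl)silyl]-1-hydroxy-2-methylhepta-3,5-dien-2-yl]-2,2-dimethyl-1,3-dioxolan-4-yl}-3-methylbut-2-enal
Product: 28 (2S,3R,4R,5S,8R,9R,10R)-8-[dimethyl(phenyl)silyl]-19-hydroxy-2,3-(isopropylidenedioxy)-12,13,14,15,16-pentanorlabd-6-en-11-al
Conditions: Me2AlCl (2.2 equiv), CH2Cl2, −78 to −30 °C
Reagents that add atoms: none
Why: Type 1 intramolecular Diels–Alder reaction: the Me2AlCl-bound E-enal C9=C10 (LUMO largest at C-10) and the electron-rich dienylsilane C5=C6–C7=C8 (HOMO largest at C-5) should combine in a concerted, asynchronous [4+2] event in which C5–C10 bonding runs ahead of C8–C9 bonding at the hindered silyl-bearing terminus; the closest known reaction type is the Lewis-acid-promoted cyclisation of 1,3,9-decatrienals to trans-fused octalins, together with the use of 1-silyl dienes to give allylsilane adducts. Ring B closes as the new cyclohexene of the [4+2] addition (suprafacial on both components) and ring A closes at the same time as the six-membered ring spanned by the four-atom tether C-1 to C-4 in a chair-like arrangement. C-9 and C-10 follow from the E-geometry of the dienophile (C-11 cis to the C-10 methyl), the trans ring fusion (H-5 anti to the C-10 methyl) from the transition state with the aluminium-bound formyl group endo, and C-8 (silyl cis to formyl, a temporary centre) from the E-silyl diene terminus. The step needs endo over exo selectivity and one diene face over the other; the face is secured by the tether, because only the chair with the C-2 oxygen equatorial, the C-3 oxygen axial and the C-4 methyl equatorial avoids a 1,3,5-triaxial array of the C-2 oxygen, the C-4 methyl and the C-10 methyl, and the cis-dioxolane holds C-1 and C-4 gauche as required. The first equivalent of Me2AlCl is consumed by the C-19 hydroxyl (aluminium alkoxide) and the second activates the aldehyde.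

**Step 17**
Reactants: 28 (2S,3R,4R,5S,8R,9R,10R)-8-[dimethyl(phenyl)silyl]-19-hydroxy-2,3-(isopropylidenedioxy)-12,13,14,15,16-pentanorlabd-6-en-11-al; 29 methyltriphenylphosphonium bromide
Product: 30 (2S,3R,4R,5S,8R,9S,10R)-8-[dimethyl(phenyl)silyl]-2,3-(isopropylidenedioxy)-13,14,15,16-tetranorlabda-6,11-dien-19-ol
Conditions: 29 (3 equiv), KOt-Bu (3 equiv), THF, 0 °C to rt
Reagents that add atoms: methyltriphenylphosphonium bromide, C[P+](c1ccccc1)(c1ccccc1)c1ccccc1.[Br-]
Why: Wittig methylenation of the hindered aldehyde with the small non-stabilised ylide; excess ylide tolerates the free hydroxyl, and C-9 keeps its equatorial substituent.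

**Step 18**
Reactants: 31 tert-butyl 3-oxobutanoate; 32 trifluoromethanesulfonic anhydride
Product: 33 tert-butyl (2E)-3-[(trifluoromethanesulfonyl)oxy]but-2-enoate
Conditions: aq. Me4NOH, hexane, 5 °C; then 32, 5 °C to rt
Reagents that add atoms: trifluoromethanesulfonic anhydride, O=S(=O)(OS(=O)(=O)C(F)(F)F)C(F)(F)F
Why: O-triflation of the non-chelated (tetramethylammonium) enolate of the β-keto ester, which should give the E-enol triflate (triflate trans to the ester).

**Step 19**
Reactants: 30 (2S,3R,4R,5S,8R,9S,10R)-8-[dimethyl(phenyl)silyl]-2,3-(isopropylidenedioxy)-13,14,15,16-tetranorlabda-6,11-dien-19-ol; 34 9-borabicyclo[3.3.1]nonane; 33 tert-butyl (2E)-3-[(trifluoromethanesulfonyl)oxy]but-2-enoate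
Product: 36 tert-butyl (2S,3R,4R,5S,8R,9S,10R,13E)-8-[dimethyl(phenyl)silyl]-19-hydroxy-2,3-(isopropylidenedioxy)labda-6,13-dien-15-oate, via alkylborane 35 (not isolated)
Conditions: 34 (2.5 equiv), THF, rt; then 33, PdCl2(dppf) (5 mol %), K3PO4 (3 M aq), DMF, rt
Reagents that add atoms: tert-butyl (2E)-3-[(trifluoromethanesulfonyl)oxy]but-2-enoate, CC(C)(C)OC(=O)/C=C(\C)OS(=O)(=O)C(F)(F)F
Why: anti-Markovnikov hydroboration of the only monosubstituted alkene by the bulky borane, followed by B-alkyl Suzuki–Miyaura coupling with retention of the triflate geometry, installs C-12 to C-16 with the 13E double bond.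

**Step 20**
Reactants: 36 tert-butyl (2S,3R,4R,5S,8R,9S,10R,13E)-8-[dimethyl(phenyl)silyl]-19-hydroxy-2,3-(isopropylidenedioxy)labda-6,13-dien-15-oate
Product: 37 tert-butyl (2S,3R,4S,5S,8R,9S,10R,13E)-8-[dimethyl(phenyl)silyl]-2,3-(isopropylidenedioxy)-19-oxolabda-6,13-dien-15-oate
Conditions: Dess–Martin periodinane, NaHCO3, CH2Cl2, 0 °C to rt
Reagents that add atoms: none
Why: Dess–Martin oxidation of the neopentyl primary alcohol to the non-enolisable C-19 aldehyde under buffered conditions that spare the allylsilane and the acetonide.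

**Step 21**
Reactants: 37 tert-butyl (2S,3R,4S,5S,8R,9S,10R,13E)-8-[dimethyl(phenyl)silyl]-2,3-(isopropylidenedioxy)-19-oxolabda-6,13-dien-15-oate
Product: 39 (2S,3R,4S,5S,9R,10S,13E)-2,3-dihydroxy-19-oxolabda-7,13-dien-15-oic acid, via Δ7 acetonide ester 38 (not isolated)
Conditions: TFA/CH2Cl2/H2O (10:10:1), 0 °C to rt
Reagents that add atoms: none
Why: protodesilylation of the allylsilane (SE2': protonation at C-6, loss of silicon from C-8) should move the double bond regiospecifically to C7=C8, and the same acid hydrolyses the acetonide and cleaves the tert-butyl ester with loss of isobutene.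

**Step 22**
Reactants: 39 (2S,3R,4S,5S,9R,10S,13E)-2,3-dihydroxy-19-oxolabda-7,13-dien-15-oic acid; 40 acetic anhydride
Product: 42 (2S,3R,4S,5S,9R,10S,13E)-2,3-diacetoxy-19-oxolabda-7,13-dien-15-oic acid, via mixed anhydride 41 (not isolated)
Conditions: 40, pyridine, DMAP (cat.), CH2Cl2, rt; then THF/aq. NaHCO3, rt
Reagents that add atoms: acetic anhydride, CC(=O)OC(C)=O
Why: DMAP-catalysed acylation of both secondary hydroxyls; the mixed anhydride formed at C-15 is hydrolysed in the aqueous work-up, which should leave the target.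

**Compound list**

1 | diethyl (R)-malate | CCOC(=O)[C@H](O)CC(=O)OCC | starting material
2 | iodomethane | CI | starting material
3 | diethyl (2R,3S)-2-hydroxy-3-methylbutanedioate | CCOC(=O)[C@H](O)[C@H](C)C(=O)OCC | intermediate
4 | 3-bromoprop-1-ene | C=CCBr | starting material
5 | diethyl (2S,3R)-3-hydroxy-2-methyl-2-(prop-2-en-1-yl)butanedioate | CCOC(=O)[C@H](O)[C@](C)(CC=C)C(=O)OCC | intermediate
6 | triethylsilyl trifluoromethanesulfonate | CC[Si](CC)(CC)OS(=O)(=O)C(F)(F)F | starting material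
7 | diethyl (2S,3R)-2-methyl-2-(prop-2-en-1-yl)-3-[(triethylsilyl)oxy]butanedioate | CCOC(=O)[C@H](O[Si](CC)(CC)CC)[C@](C)(CC=C)C(=O)OCC | intermediate
8 | diethyl (2S,3R)-2-methyl-2-[(1E)-prop-1-en-1-yl]-3-[(triethylsilyl)oxy]butanedioate | CCOC(=O)[C@H](O[Si](CC)(CC)CC)[C@](C)(/C=C/C)C(=O)OCC | intermediate
9 | ozone | [O-][O+]=O | starting material
10 | diethyl (2R,3R)-2-formyl-2-methyl-3-[(triethylsilyl)oxy]butanedioate | CCOC(=O)[C@H](O[Si](CC)(CC)CC)[C@](C)(C=O)C(=O)OCC | intermediate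
11 | ethyl but-2-ynoate | CCOC(=O)C#CC | starting material
12 | 2-[dimethyl(phenyl)silyl]-4,4,5,5-tetramethyl-1,3,2-dioxaborolane | CC1(C)OB(OC1(C)C)[Si](C)(C)c1ccccc1 | starting material
13 | ethyl (2E)-3-[dimethyl(phenyl)silyl]but-2-enoate | CCOC(=O)/C=C(\C)[Si](C)(C)c1ccccc1 | intermediate
14 | (2E)-3-[dimethyl(phenyl)silyl]but-2-en-1-ol | OC/C=C(\C)[Si](C)(C)c1ccccc1 | intermediate
15 | triethyl phosphite | CCOP(OCC)OCC | starting material
16 | diethyl {(2E)-3-[dimethyl(phenyl)silyl]but-2-en-1-yl}phosphonate | CCOP(=O)(OCC)C/C=C(\C)[Si](C)(C)c1ccccc1 | intermediate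
17 | diethyl (2S,3R)-2-{(1E,3E)-4-[dimethyl(phenyl)silyl]penta-1,3-dien-1-yl}-2-methyl-3-[(triethylsilyl)oxy]butanedioate | CCOC(=O)[C@H](O[Si](CC)(CC)CC)[C@](C)(/C=C/C=C(\C)[Si](C)(C)c1ccccc1)C(=O)OCC | intermediate
18 | ethyl (2S,3R)-2-{(1E,3E)-4-[dimethyl(phenyl)silyl]penta-1,3-dien-1-yl}-2-methyl-4-oxo-3-[(triethylsilyl)oxy]butanoate | O=C[C@H](O[Si](CC)(CC)CC)[C@](C)(/C=C/C=C(\C)[Si](C)(C)c1ccccc1)C(=O)OCC | intermediate
19 | methyl 3-methylbut-2-enoate | COC(=O)C=C(C)C | starting material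
20 | chlorotrimethylsilane | C[Si](C)(C)Cl | starting material
21 | [(1-methoxy-3-methylbuta-1,3-dien-1-yl)oxy]trimethylsilane (isomer mixture at the ketene acetal) | COC(O[Si](C)(C)C)=CC(C)=C | intermediate
22 | 8-ethyl 1-methyl (2E,5S,6R,7S)-7-{(1E,3E)-4-[dimethyl(phenyl)silyl]penta-1,3-dien-1-yl}-5-hydroxy-3,7-dimethyl-6-[(triethylsilyl)oxy]oct-2-enedioate | COC(=O)/C=C(\C)C[C@H](O)[C@H](O[Si](CC)(CC)CC)[C@](C)(/C=C/C=C(\C)[Si](C)(C)c1ccccc1)C(=O)OCC | intermediate
23 | 2,2-dimethoxypropane | COC(C)(C)OC | starting material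
24 | 8-ethyl 1-methyl (2E,5S,6R,7S)-7-{(1E,3E)-4-[dimethyl(phenyl)silyl]penta-1,3-dien-1-yl}-5,6-dihydroxy-3,7-dimethyloct-2-enedioate | COC(=O)/C=C(\C)C[C@H](O)[C@H](O)[C@](C)(/C=C/C=C(\C)[Si](C)(C)c1ccccc1)C(=O)OCC | intermediate
25 | ethyl (2S,3E,5E)-6-[dimethyl(phenyl)silyl]-2-{(4R,5S)-5-[(2E)-4-methoxy-2-methyl-4-oxobut-2-en-1-yl]-2,2-dimethyl-1,3-dioxolan-4-yl}-2-methylhepta-3,5-dienoate | COC(=O)/C=C(\C)C[C@@H]1OC(C)(C)O[C@@H]1[C@](C)(/C=C/C=C(\C)[Si](C)(C)c2ccccc2)C(=O)OCC | intermediate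
26 | (2R,3E,5E)-6-[dimethyl(phenyl)silyl]-2-{(4R,5S)-5-[(2E)-4-hydroxy-2-methylbut-2-en-1-yl]-2,2-dimethyl-1,3-dioxolan-4-yl}-2-methylhepta-3,5-dien-1-ol | OC/C=C(\C)C[C@@H]1OC(C)(C)O[C@@H]1[C@](C)(/C=C/C=C(\C)[Si](C)(C)c2ccccc2)CO | intermediate
27 | (2E)-4-{(4S,5R)-5-[(2R,3E,5E)-6-[dimethyl(phenyl)silyl]-1-hydroxy-2-methylhepta-3,5-dien-2-yl]-2,2-dimethyl-1,3-dioxolan-4-yl}-3-methylbut-2-enal | O=C/C=C(\C)C[C@@H]1OC(C)(C)O[C@@H]1[C@](C)(/C=C/C=C(\C)[Si](C)(C)c2ccccc2)CO | intermediate
28 | (2S,3R,4R,5S,8R,9R,10R)-8-[dimethyl(phenyl)silyl]-19-hydroxy-2,3-(isopropylidenedioxy)-12,13,14,15,16-pentanorlabd-6-en-11-al (trans-fused; CHO-9, silyl-8, CH3-10 and CH2OH-4 on one face; H-5, CH3-8, CH3-4 and both dioxolane oxygens on the other) | CC1(C)O[C@H]2C[C@@]3(C)[C@H](C=O)[C@](C)([Si](C)(C)c4ccccc4)C=C[C@@H]3[C@](C)(CO)[C@H]2O1 | intermediate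
29 | methyltriphenylphosphonium bromide | C[P+](c1ccccc1)(c1ccccc1)c1ccccc1.[Br-] | starting material
30 | (2S,3R,4R,5S,8R,9S,10R)-8-[dimethyl(phenyl)silyl]-2,3-(isopropylidenedioxy)-13,14,15,16-tetranorlabda-6,11-dien-19-ol | CC1(C)O[C@H]2C[C@@]3(C)[C@H](C=C)[C@](C)([Si](C)(C)c4ccccc4)C=C[C@@H]3[C@](C)(CO)[C@H]2O1 | intermediate
31 | tert-butyl 3-oxobutanoate | CC(=O)CC(=O)OC(C)(C)C | starting material
32 | trifluoromethanesulfonic anhydride | O=S(=O)(OS(=O)(=O)C(F)(F)F)C(F)(F)F | starting material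
33 | tert-butyl (2E)-3-[(trifluoromethanesulfonyl)oxy]but-2-enoate | CC(C)(C)OC(=O)/C=C(\C)OS(=O)(=O)C(F)(F)F | intermediate
34 | 9-borabicyclo[3.3.1]nonane | B1C2CCCC1CCC2 | starting material
35 | 12-(9-borabicyclo[3.3.1]nonan-9-yl) adduct of 30 with the C-19 oxygen as its 9-borabicyclononyl borinate | CC1(C)O[C@H]2C[C@@]3(C)[C@H](CCB4C5CCCC4CCC5)[C@](C)([Si](C)(C)c6ccccc6)C=C[C@@H]3[C@](C)(COB7C8CCCC7CCC8)[C@H]2O1 | intermediate
36 | tert-butyl (2S,3R,4R,5S,8R,9S,10R,13E)-8-[dimethyl(phenyl)silyl]-19-hydroxy-2,3-(isopropylidenedioxy)labda-6,13-dien-15-oate | CC1(C)O[C@H]2C[C@@]3(C)[C@H](CC/C(C)=C/C(=O)OC(C)(C)C)[C@](C)([Si](C)(C)c4ccccc4)C=C[C@@H]3[C@](C)(CO)[C@H]2O1 | intermediate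
37 | tert-butyl (2S,3R,4S,5S,8R,9S,10R,13E)-8-[dimethyl(phenyl)silyl]-2,3-(isopropylidenedioxy)-19-oxolabda-6,13-dien-15-oate | CC1(C)O[C@H]2C[C@@]3(C)[C@H](CC/C(C)=C/C(=O)OC(C)(C)C)[C@](C)([Si](C)(C)c4ccccc4)C=C[C@@H]3[C@](C)(C=O)[C@H]2O1 | intermediate
38 | tert-butyl (2S,3R,4S,5S,9R,10S,13E)-2,3-(isopropylidenedioxy)-19-oxolabda-7,13-dien-15-oate | CC1(C)O[C@H]2C[C@@]3(C)[C@H](CC/C(C)=C/C(=O)OC(C)(C)C)C(C)=CC[C@@H]3[C@](C)(C=O)[C@H]2O1 | intermediate
39 | (2S,3R,4S,5S,9R,10S,13E)-2,3-dihydroxy-19-oxolabda-7,13-dien-15-oic acid | O[C@H]1C[C@@]2(C)[C@H](CC/C(C)=C/C(=O)O)C(C)=CC[C@@H]2[C@](C)(C=O)[C@H]1O | intermediate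
40 | acetic anhydride | CC(=O)OC(C)=O | starting material
41 | acetic (2S,3R,4S,5S,9R,10S,13E)-2,3-diacetoxy-19-oxolabda-7,13-dien-15-oic anhydride | CC(=O)O[C@H]1C[C@@]2(C)[C@H](CC/C(C)=C/C(=O)OC(C)=O)C(C)=CC[C@@H]2[C@](C)(C=O)[C@H]1OC(C)=O | intermediate
42 | (2S,3R,4S,5S,9R,10S,13E)-2,3-diacetoxy-19-oxolabda-7,13-dien-15-oic acid | CC(=O)O[C@H]1C[C@@]2(C)[C@H](CC/C(C)=C/C(=O)O)C(C)=CC[C@@H]2[C@](C)(C=O)[C@H]1OC(C)=O | target

**Totals**

Total step count: 22.
Longest linear sequence: 17 steps (steps 1–5, 9, 10, 12–17 and 19–22, from diethyl (R)-malate).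

**Steps most likely to fail**

1. Step 16. The fully substituted, silyl-bearing C-8 terminus may slow the ring closure enough for loss of the dienyl silyl group or E/Z isomerisation of the aluminium-bound enal to compete, and the endo and facial preferences may then erode. The fallback sets out from 27 and comes back at 28. The enal is converted with 1,2-bis(trimethylsilyloxy)ethane and catalytic TMSOTf at −78 °C into its ethylene acetal, dioxolane acetal F1. Ionisation of F1 with TMSOTf at −78 °C generates a 2-vinyl-1,3-dioxolan-2-ylium ion, a far more electrophilic dienophile, and the ionic Diels–Alder reaction should give the acetal-protected octalin F2. Mild hydrolysis (PPTS, wet acetone), which spares the allylsilane, should release aldehyde 28.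

2. Step 12. The 1,2-anti induction at C-2 may be insufficient (competition between the polar Felkin–Anh and chelated pathways next to the bulky quaternary C-4), or γ-regioselectivity may erode. The fallback sets out from 18 and comes back at 22. Reagent-controlled propargylation of 18 with allenylboronic acid pinacol ester under a chiral BINOL-derived phosphoric acid catalyst should give homopropargylic alcohol F3 with catalyst-set C-2. Zirconium-catalysed carboalumination of the terminal alkyne (Me3Al, cat. Cp2ZrCl2) and trapping of the alkenylalane with methyl chloroformate should then deliver the E-enoate 22.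

3. Step 21. The strong acid needed for three deprotections at once may cause migration of the new C7=C8 double bond towards C8=C9, or Prins-type closure of the C-19 aldehyde onto it. The fallback sets out from 36 and comes back at 42. Protodesilylation is done first with catalytic TsOH·H2O in CH2Cl2 while C-19 is still an alcohol, which should give C-19 alcohol F4. Dess–Martin oxidation gives 38, aqueous acetic acid removes the acetonide to give diol F5, and acetylation (Ac2O, pyridine, DMAP) gives diacetate tert-butyl ester F6. The ester is then cleaved without protic acid (TMSOTf, 2,6-lutidine, CH2Cl2; aqueous work-up) to give 42.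

**Further compounds**

F1 | step 16 | (2R,3E,5E)-6-[dimethyl(phenyl)silyl]-2-{(4R,5S)-5-[(2E)-3-(1,3-dioxolan-2-yl)-2-methylprop-2-en-1-yl]-2,2-dimethyl-1,3-dioxolan-4-yl}-2-methylhepta-3,5-dien-1-ol | O1CCOC1/C=C(\C)C[C@@H]2OC(C)(C)O[C@@H]2[C@](C)(/C=C/C=C(\C)[Si](C)(C)c3ccccc3)CO
F2 | step 16 | (2S,3R,4R,5S,8R,9R,10R)-8-[dimethyl(phenyl)silyl]-11,11-(ethylenedioxy)-2,3-(isopropylidenedioxy)-12,13,14,15,16-pentanorlabd-6-en-19-ol | CC1(C)O[C@H]2C[C@@]3(C)[C@H](C4OCCO4)[C@](C)([Si](C)(C)c5ccccc5)C=C[C@@H]3[C@](C)(CO)[C@H]2O1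
F3 | step 12 | ethyl (2S,3R,4S)-2-{(1E,3E)-4-[dimethyl(phenyl)silyl]penta-1,3-dien-1-yl}-4-hydroxy-2-methyl-3-[(triethylsilyl)oxy]hept-6-ynoate | C#CC[C@H](O)[C@H](O[Si](CC)(CC)CC)[C@](C)(/C=C/C=C(\C)[Si](C)(C)c1ccccc1)C(=O)OCC
F4 | step 21 | tert-butyl (2S,3R,4R,5S,9R,10S,13E)-19-hydroxy-2,3-(isopropylidenedioxy)labda-7,13-dien-15-oate | CC1(C)O[C@H]2C[C@@]3(C)[C@H](CC/C(C)=C/C(=O)OC(C)(C)C)C(C)=CC[C@@H]3[C@](C)(CO)[C@H]2O1
F5 | step 21 | tert-butyl (2S,3R,4S,5S,9R,10S,13E)-2,3-dihydroxy-19-oxolabda-7,13-dien-15-oate | O[C@H]1C[C@@]2(C)[C@H](CC/C(C)=C/C(=O)OC(C)(C)C)C(C)=CC[C@@H]2[C@](C)(C=O)[C@H]1O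
F6 | step 21 | tert-butyl (2S,3R,4S,5S,9R,10S,13E)-2,3-diacetoxy-19-oxolabda-7,13-dien-15-oate | CC(=O)O[C@H]1C[C@@]2(C)[C@H](CC/C(C)=C/C(=O)OC(C)(C)C)C(C)=CC[C@@H]2[C@](C)(C=O)[C@H]1OC(C)=O
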